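**Retrosynthetic overview**
1. Target ⇒ acetal hydrolysis and reductive removal of a C3 carbonyl (through a para-quinone methide) from a 3-aryl-2-isopropylidene-indan-1-one; the isopropylidene comes from an aldol condensation with acetone.
2. Key disconnection, C1–C7a (closes the five-membered ring): the β-carbon of an aryl enone is made nucleophilic as a chiral boron homoenolate (β-boryl ketone) and joined intramolecularly to an aryl bromide carbon. The C1 configuration is set by asymmetric conjugate borylation of a 2'-bromochalcone and carried over with retention.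
3. Chalcone ⇒ arylmagnesium reagent (from 2-bromo-6-hydroxybenzaldehyde, iodinated para to OH, CHO masked as acetal) + Weinreb cinnamamide of the benzodioxine aldehyde.
4. Benzodioxine ⇒ 2,3-dihydroxy-5-methylbenzaldehyde + (R)-3,3-dimethylglycidyl sulfonate (Sharpless epoxidation of prenol); O-alkylation then 6-exo epoxide opening sets the (S) centre.
5. Ring order: dioxane ring first (on the fragment), cyclopentane ring in the key step; both benzene rings are bought.

Assumption: atom labels in the text (C1, C2, C3, C3a, C7, C7a) are those of the target drawn as a 1-aryl-2-isopropylidene-indane (C1 carries the aryl group, C7 the formyl group). The ligand antipode in step 9 is confirmed on the first run and the mirror-image ligand is used if the sense of induction is opposite.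

**Step 1**
Reactants: 1 3-methylbut-2-en-1-ol (prenol)
Product: 3 [(2R)-3,3-dimethyloxiran-2-yl]methyl 3-nitrobenzenesulfonate, via epoxy alcohol 2 (not isolated)
Conditions: Ti(OiPr)4 (5 mol%), D-(−)-diisopropyl tartrate (6 mol%), t-BuOOH, 4 Å sieves, CH2Cl2, −20 °C; P(OMe)3; then Et3N, cat. DMAP, 3-O2NC6H4SO2Cl, −10 °C; recrystallise
Reagents that add atoms: tert-butyl hydroperoxide CC(C)(C)OO; 3-nitrobenzenesulfonyl chloride O=S(=O)(Cl)c1cccc([N+](=O)[O-])c1
Why: Sharpless asymmetric epoxidation, in which the D-(−)-tartrate titanium catalyst delivers oxygen to the alkene face that gives the (2R)-epoxy alcohol, trapped in situ as the crystalline sulfonate because the free epoxy alcohol is volatile and water-soluble.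

**Step 2**
Reactants: 4 2-methoxy-4-methylphenol (creosol)
Product: 5 2-hydroxy-3-methoxy-5-methylbenzaldehyde
Conditions: MgCl2, Et3N, (CH2O)n, MeCN, reflux
Reagents that add atoms: paraformaldehyde (formaldehyde) C=O
Why: magnesium phenoxide-directed ortho-formylation (Casnati–Skattebøl type), with only one ortho position free.

**Step 3**
Reactants: 5 2-hydroxy-3-methoxy-5-methylbenzaldehyde
Product: 6 2,3-dihydroxy-5-methylbenzaldehyde
Conditions: BBr3, CH2Cl2, −78 °C to rt; H2O
Reagents that add atoms: none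
Why: Lewis acid cleavage of the aryl methyl ether (BBr3 demethylation).

**Step 4**
Reactants: 6 2,3-dihydroxy-5-methylbenzaldehyde; 3 [(2R)-3,3-dimethyloxiran-2-yl]methyl 3-nitrobenzenesulfonate
Product: 8 (3S)-3-(2-hydroxypropan-2-yl)-7-methyl-2,3-dihydro-1,4-benzodioxine-5-carbaldehyde, via epoxy ether 7 (not isolated)
Conditions: NaH (2.2 equiv), DMSO, rt; add 3, rt then 70 °C; aq. NH4Cl
Reagents that add atoms: none
Why: Williamson alkylation of the dianion at the more nucleophilic 3-oxide (the 2-oxide is conjugated with and chelated to the aldehyde), then 6-exo-tet epoxide opening by the 2-phenoxide at the secondary carbon with inversion, so the (2R)-epoxide gives the (S) dioxane carbon.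

**Step 5**
Reactants: 8 (3S)-3-(2-hydroxypropan-2-yl)-7-methyl-2,3-dihydro-1,4-benzodioxine-5-carbaldehyde; 9 diethyl {2-[methoxy(methyl)amino]-2-oxoethyl}phosphonate
Product: 10 (2E)-3-[(3S)-3-(2-hydroxypropan-2-yl)-7-methyl-2,3-dihydro-1,4-benzodioxin-5-yl]-N-methoxy-N-methylprop-2-enamide
Conditions: LiCl, DBU, MeCN, rt
Reagents that add atoms: none
Why: Horner–Wadsworth–Emmons olefination under Masamune–Roush conditions, E-selective and tolerant of the free tertiary alcohol.

**Step 6**
Reactants: 11 2-bromo-6-hydroxybenzaldehyde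
Product: 12 2-bromo-6-hydroxy-3-iodobenzaldehyde
Conditions: N-iodosuccinimide, TsOH·H2O (10 mol%), MeCN, rt
Reagents that add atoms: N-iodosuccinimide O=C1CCC(=O)N1I
Why: electrophilic aromatic iodination, where OH (para), Br (ortho) and CHO (meta) all direct to C3.

**Step 7**
Reactants: 12 2-bromo-6-hydroxy-3-iodobenzaldehyde
Product: 13 3-bromo-2-(5,5-dimethyl-1,3-dioxan-2-yl)-4-iodophenol
Conditions: 2,2-dimethylpropane-1,3-diol, TsOH·H2O (5 mol%), toluene, reflux, Dean–Stark
Reagents that add atoms: 2,2-dimethylpropane-1,3-diol OCC(C)(C)CO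
Why: acid-catalysed acetalisation with azeotropic removal of water; the cyclic acetal survives the later basic, organometallic and hydride steps.

**Step 8**
Reactants: 13 3-bromo-2-(5,5-dimethyl-1,3-dioxan-2-yl)-4-iodophenol; 10 (2E)-3-[(3S)-3-(2-hydroxypropan-2-yl)-7-methyl-2,3-dihydro-1,4-benzodioxin-5-yl]-N-methoxy-N-methylprop-2-enamide
Product: 15 (2E)-1-[2-bromo-3-(5,5-dimethyl-1,3-dioxan-2-yl)-4-hydroxyphenyl]-3-[(3S)-3-(2-hydroxypropan-2-yl)-7-methyl-2,3-dihydro-1,4-benzodioxin-5-yl]prop-2-en-1-one, via arylmagnesium chloride 14 (not isolated)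
Conditions: 13, i-PrMgCl·LiCl (2.1 equiv), THF, −20 to 0 °C; then 10 (pre-treated with t-BuMgCl, 1.0 equiv, THF, −20 °C), −20 °C to rt; aq. NH4Cl
Reagents that add atoms: none
Why: iodine–magnesium exchange (the carbon–iodine bond reacts, the carbon–bromine bond does not) followed by Weinreb ketone synthesis, the chelated tetrahedral adduct preventing over-addition and conjugate addition.

**Step 9**
Reactants: 15 (2E)-1-[2-bromo-3-(5,5-dimethyl-1,3-dioxan-2-yl)-4-hydroxyphenyl]-3-[(3S)-3-(2-hydroxypropan-2-yl)-7-methyl-2,3-dihydro-1,4-benzodioxin-5-yl]prop-2-en-1-one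
Product: 16 (3S)-1-[2-bromo-3-(5,5-dimethyl-1,3-dioxan-2-yl)-4-hydroxyphenyl]-3-[(3S)-3-(2-hydroxypropan-2-yl)-7-methyl-2,3-dihydro-1,4-benzodioxin-5-yl]-3-(4,4,5,5-tetramethyl-1,3,2-dioxaborolan-2-yl)propan-1-one
Conditions: CuCl (5 mol%), (R)-1-[(SP)-2-(diphenylphosphino)ferrocenyl]ethyldicyclohexylphosphine (6 mol%), NaOt-Bu (10 mol%), B2pin2 (1.1 equiv), MeOH (2 equiv), THF, rt
Reagents that add atoms: bis(pinacolato)diboron CC1(C)OB(OC1(C)C)B1OC(C)(C)C(C)(C)O1
Why: copper-catalysed asymmetric conjugate borylation of a chalcone, in which the chiral bisphosphine copper boryl adds to one face of the enone and so sets the carbon–boron stereocentre as (S).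

**Step 10**
Reactants: 16 (3S)-1-[2-bromo-3-(5,5-dimethyl-1,3-dioxan-2-yl)-4-hydroxyphenyl]-3-[(3S)-3-(2-hydroxypropan-2-yl)-7-methyl-2,3-dihydro-1,4-benzodioxin-5-yl]-3-(4,4,5,5-tetramethyl-1,3,2-dioxaborolan-2-yl)propan-1-one
Product: 17 (3R)-4-(5,5-dimethyl-1,3-dioxan-2-yl)-5-hydroxy-3-[(3S)-3-(2-hydroxypropan-2-yl)-7-methyl-2,3-dihydro-1,4-benzodioxin-5-yl]-2,3-dihydro-1H-inden-1-one
Conditions: Pd2(dba)3 (4 mol%; dba = dibenzylideneacetone), PPh3 (32 mol%), Ag2O (1.5 equiv), DME, 85 °C
Reagents that add atoms: none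
Why: Proposed new method: intramolecular Suzuki–Miyaura coupling of the boron homoenolate, in which zerovalent palladium inserts into the aryl bromide, the secondary benzylic carbon–boron bond transmetalates with Ag2O assistance through a closed four-centre transition state with retention (six-membered palladacycle) and reductive elimination to the five-membered ring outruns β-hydride elimination, so the enone β-carbon (an acceptor carbon) is joined to the aryl bromide carbon and (S)-16 gives (3R)-17; the closest known reactions are the Ag2O-promoted stereoretentive Suzuki–Miyaura coupling of enantioenriched secondary benzylic boronic esters and the cross-coupling of β-boryl carbonyl compounds.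

**Step 11**
Reactants: 17 (3R)-4-(5,5-dimethyl-1,3-dioxan-2-yl)-5-hydroxy-3-[(3S)-3-(2-hydroxypropan-2-yl)-7-methyl-2,3-dihydro-1,4-benzodioxin-5-yl]-2,3-dihydro-1H-inden-1-one
Product: 18 (3R)-4-(5,5-dimethyl-1,3-dioxan-2-yl)-5-hydroxy-3-[(3S)-3-(2-hydroxypropan-2-yl)-7-methyl-2,3-dihydro-1,4-benzodioxin-5-yl]-2-(propan-2-ylidene)-2,3-dihydro-1H-inden-1-one
Conditions: KOH (10 equiv), acetone/EtOH, 45 °C
Reagents that add atoms: acetone CC(C)=O
Why: crossed aldol condensation of the only enolisable methylene with acetone and E1cB dehydration, which places the tetrasubstituted alkene exocyclic and conjugated without any cationic step; the stereocentre is β to the carbonyl and is not touched.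

**Step 12**
Reactants: 18 (3R)-4-(5,5-dimethyl-1,3-dioxan-2-yl)-5-hydroxy-3-[(3S)-3-(2-hydroxypropan-2-yl)-7-methyl-2,3-dihydro-1,4-benzodioxin-5-yl]-2-(propan-2-ylidene)-2,3-dihydro-1H-inden-1-one
Product: 21 Diaporindene G [(3R)-5-hydroxy-3-[(3S)-3-(2-hydroxypropan-2-yl)-7-methyl-2,3-dihydro-1,4-benzodioxin-5-yl]-2-(propan-2-ylidene)-2,3-dihydro-1H-indene-4-carbaldehyde], via indanol 19 (not isolated), via acetal 20 (not isolated)
Conditions: NaBH4, CeCl3·7H2O, MeOH/THF, 0 °C; then NaBH4 (excess), 2 M aq. NaOH, 65 °C; then 1 M HCl, THF, rt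
Reagents that add atoms: water O
Why: Luche 1,2-reduction, then reductive deoxygenation of the para-hydroxybenzylic allylic alcohol (the phenoxide expels hydroxide to a para-quinone methide, which borohydride reduces at the less hindered benzylic carbon so the exocyclic alkene stays in place), then mild acid hydrolysis of the acetal; the stereocentres are not involved.

**Compound list**
1 | 3-methylbut-2-en-1-ol (prenol) | CC(C)=CCO | starting material
2 | [(2R)-3,3-dimethyloxiran-2-yl]methanol | CC1(C)O[C@@H]1CO | intermediate (not isolated)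
3 | [(2R)-3,3-dimethyloxiran-2-yl]methyl 3-nitrobenzenesulfonate | CC1(C)O[C@@H]1COS(=O)(=O)c1cccc([N+](=O)[O-])c1 | intermediate
4 | 2-methoxy-4-methylphenol (creosol) | COc1cc(C)ccc1O | starting material
5 | 2-hydroxy-3-methoxy-5-methylbenzaldehyde | COc1cc(C)cc(C=O)c1O | intermediate
6 | 2,3-dihydroxy-5-methylbenzaldehyde | Cc1cc(O)c(O)c(C=O)c1 | intermediate
7 | 3-{[(2R)-3,3-dimethyloxiran-2-yl]methoxy}-2-hydroxy-5-methylbenzaldehyde (present as its sodium phenoxide) | Cc1cc(C=O)c(O)c(OC[C@H]2OC2(C)C)c1 | intermediate (not isolated)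
8 | (3S)-3-(2-hydroxypropan-2-yl)-7-methyl-2,3-dihydro-1,4-benzodioxine-5-carbaldehyde | O=Cc1cc(C)cc2c1O[C@H](C(C)(C)O)CO2 | intermediate
9 | diethyl {2-[methoxy(methyl)amino]-2-oxoethyl}phosphonate | CCOP(=O)(OCC)CC(=O)N(C)OC | starting material
10 | (2E)-3-[(3S)-3-(2-hydroxypropan-2-yl)-7-methyl-2,3-dihydro-1,4-benzodioxin-5-yl]-N-methoxy-N-methylprop-2-enamide | CON(C)C(=O)/C=C/c1cc(C)cc2c1O[C@H](C(C)(C)O)CO2 | intermediate
11 | 2-bromo-6-hydroxybenzaldehyde | O=Cc1c(O)cccc1Br | starting material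
12 | 2-bromo-6-hydroxy-3-iodobenzaldehyde | O=Cc1c(O)ccc(I)c1Br | intermediate
13 | 3-bromo-2-(5,5-dimethyl-1,3-dioxan-2-yl)-4-iodophenol | Oc1ccc(I)c(Br)c1C1OCC(C)(C)CO1 | intermediate
14 | chloromagnesium 3-bromo-4-(chloromagnesio)-2-(5,5-dimethyl-1,3-dioxan-2-yl)phenolate | Cl[Mg]Oc1ccc([Mg]Cl)c(Br)c1C1OCC(C)(C)CO1 | intermediate (not isolated)
15 | (2E)-1-[2-bromo-3-(5,5-dimethyl-1,3-dioxan-2-yl)-4-hydroxyphenyl]-3-[(3S)-3-(2-hydroxypropan-2-yl)-7-methyl-2,3-dihydro-1,4-benzodioxin-5-yl]prop-2-en-1-one | O=C(/C=C/c1cc(C)cc2c1O[C@H](C(C)(C)O)CO2)c1ccc(O)c(C2OCC(C)(C)CO2)c1Br | intermediate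
16 | (3S)-1-[2-bromo-3-(5,5-dimethyl-1,3-dioxan-2-yl)-4-hydroxyphenyl]-3-[(3S)-3-(2-hydroxypropan-2-yl)-7-methyl-2,3-dihydro-1,4-benzodioxin-5-yl]-3-(4,4,5,5-tetramethyl-1,3,2-dioxaborolan-2-yl)propan-1-one | O=C(C[C@H](B1OC(C)(C)C(C)(C)O1)c1cc(C)cc2c1O[C@H](C(C)(C)O)CO2)c1ccc(O)c(C2OCC(C)(C)CO2)c1Br | intermediate
17 | (3R)-4-(5,5-dimethyl-1,3-dioxan-2-yl)-5-hydroxy-3-[(3S)-3-(2-hydroxypropan-2-yl)-7-methyl-2,3-dihydro-1,4-benzodioxin-5-yl]-2,3-dihydro-1H-inden-1-one | O=C1C[C@@H](c2cc(C)cc3c2O[C@H](C(C)(C)O)CO3)c2c1ccc(O)c2C1OCC(C)(C)CO1 | intermediate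
18 | (3R)-4-(5,5-dimethyl-1,3-dioxan-2-yl)-5-hydroxy-3-[(3S)-3-(2-hydroxypropan-2-yl)-7-methyl-2,3-dihydro-1,4-benzodioxin-5-yl]-2-(propan-2-ylidene)-2,3-dihydro-1H-inden-1-one | CC(C)=C1C(=O)c2ccc(O)c(C3OCC(C)(C)CO3)c2[C@@H]1c1cc(C)cc2c1O[C@H](C(C)(C)O)CO2 | intermediate
19 | (3S)-4-(5,5-dimethyl-1,3-dioxan-2-yl)-3-[(3S)-3-(2-hydroxypropan-2-yl)-7-methyl-2,3-dihydro-1,4-benzodioxin-5-yl]-2-(propan-2-ylidene)-2,3-dihydro-1H-indene-1,5-diol (both epimers at the carbinol carbon; same spatial arrangement at C3 as in 18, the descriptor changes only by the priority rules) | CC(C)=C1C(O)c2ccc(O)c(C3OCC(C)(C)CO3)c2[C@@H]1c1cc(C)cc2c1O[C@H](C(C)(C)O)CO2 | intermediate (not isolated)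
20 | (3R)-4-(5,5-dimethyl-1,3-dioxan-2-yl)-3-[(3S)-3-(2-hydroxypropan-2-yl)-7-methyl-2,3-dihydro-1,4-benzodioxin-5-yl]-2-(propan-2-ylidene)-2,3-dihydro-1H-inden-5-ol | CC(C)=C1Cc2ccc(O)c(C3OCC(C)(C)CO3)c2[C@@H]1c1cc(C)cc2c1O[C@H](C(C)(C)O)CO2 | intermediate (not isolated)
21 | Diaporindene G, (3R)-5-hydroxy-3-[(3S)-3-(2-hydroxypropan-2-yl)-7-methyl-2,3-dihydro-1,4-benzodioxin-5-yl]-2-(propan-2-ylidene)-2,3-dihydro-1H-indene-4-carbaldehyde | CC(C)=C1Cc2ccc(O)c(C=O)c2[C@@H]1c1cc(C)cc2c1O[C@H](C(C)(C)O)CO2 | target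

**Totals**
Total step count: 12. Longest linear sequence: 9 steps (4 → 5 → 6 → 8 → 10 → 15 → 16 → 17 → 18 → 21; steps 2, 3, 4, 5, 8, 9, 10, 11, 12).

**Three steps most likely to fail, each with a fallback**

Step 10 (ring closure through the boron homoenolate). The risks are protodeboronation, β-hydride elimination from the alkylpalladium intermediate, or incomplete stereochemical fidelity if an invertive, carbonyl-assisted transmetalation competes. The fallback sets out from chalcone 15 and uses the invertive pathway on purpose. The borylation of step 9 is run with the mirror-image ligand to give the (3R)-configured boronic ester F1. KHF2 in MeOH/H2O converts it into the potassium trifluoroborate F2. This is cyclised with Pd(OAc)2, 2-dicyclohexylphosphino-2',6'-diisopropoxybiphenyl and Cs2CO3 in toluene/H2O at 95 °C. β-Trifluoroborato carbonyl compounds transmetalate through an open transition state with inversion, so F2 comes back to the route at indanone 17.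

Step 11 (aldol condensation with acetone). The risks are slow enolisation of the para-phenoxide ketone, acetone self-condensation, and base-induced migration of the new alkene into the ring with loss of the C1 centre. The fallback sets out from 17 and builds the enone stepwise. Phenol and tertiary alcohol are silylated with N-(trimethylsilyl)imidazole to the bis(trimethylsilyl) ether F3. The lithium enolate (LiN(i-Pr)2, THF, −78 °C) is quenched with acetone to give the aldol adduct F4. Its only free hydroxyl is removed by mesylation and E1cB elimination (MsCl, Et3N, then DBU) to give the silylated enone F5. K2CO3 in MeOH removes both silyl groups, and the route is rejoined at enone 18.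

Step 12 (reductive deoxygenation). The risks are hydride attack at the distal isopropylidene carbon of the extended quinone methide (giving a 2-isopropyl-indene), tautomerisation of the quinone methide to a diene, or 1,4-reduction of the enone. The fallback stops after the Luche stage and isolates indanol 19. Ac2O, pyridine and DMAP convert it into the diacetate F6 (aryl acetate and allylic acetate). Pd(PPh3)4 with LiBHEt3 in THF (0 °C to rt) then forms a π-allylpalladium intermediate that takes hydride at the less hindered benzylic terminus, so the tetrasubstituted alkene is kept, and the same hydride cleaves the aryl acetate. This comes back at acetal 20, which the acid treatment of step 12 converts into 21.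

**Further compounds**
F1 | step 10 | (3R)-1-[2-bromo-3-(5,5-dimethyl-1,3-dioxan-2-yl)-4-hydroxyphenyl]-3-[(3S)-3-(2-hydroxypropan-2-yl)-7-methyl-2,3-dihydro-1,4-benzodioxin-5-yl]-3-(4,4,5,5-tetramethyl-1,3,2-dioxaborolan-2-yl)propan-1-one | O=C(C[C@@H](B1OC(C)(C)C(C)(C)O1)c1cc(C)cc2c1O[C@H](C(C)(C)O)CO2)c1ccc(O)c(C2OCC(C)(C)CO2)c1Br
F2 | step 10 | potassium {(1R)-3-[2-bromo-3-(5,5-dimethyl-1,3-dioxan-2-yl)-4-hydroxyphenyl]-1-[(3S)-3-(2-hydroxypropan-2-yl)-7-methyl-2,3-dihydro-1,4-benzodioxin-5-yl]-3-oxopropyl}trifluoroborate | O=C(C[C@@H]([B-](F)(F)F)c1cc(C)cc2c1O[C@H](C(C)(C)O)CO2)c1ccc(O)c(C2OCC(C)(C)CO2)c1Br.[K+]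
F3 | step 11 | bis(trimethylsilyl) ether of 17 (phenol and tertiary alcohol silylated, 3R) | O=C1C[C@@H](c2cc(C)cc3c2O[C@H](C(C)(C)O[Si](C)(C)C)CO3)c2c1ccc(O[Si](C)(C)C)c2C1OCC(C)(C)CO1
F4 | step 11 | 2-(2-hydroxypropan-2-yl) aldol adduct of F3 (3R, both C2 epimers) | O=C1C(C(C)(C)O)[C@@H](c2cc(C)cc3c2O[C@H](C(C)(C)O[Si](C)(C)C)CO3)c2c1ccc(O[Si](C)(C)C)c2C1OCC(C)(C)CO1
F5 | step 11 | bis(trimethylsilyl) ether of 18 (3R) | CC(C)=C1C(=O)c2ccc(O[Si](C)(C)C)c(C3OCC(C)(C)CO3)c2[C@@H]1c1cc(C)cc2c1O[C@H](C(C)(C)O[Si](C)(C)C)CO2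
F6 | step 12 | diacetate of 19 (aryl acetate and allylic acetate, both epimers at the acetoxy carbon) | CC(C)=C1C(OC(C)=O)c2ccc(OC(C)=O)c(C3OCC(C)(C)CO3)c2[C@@H]1c1cc(C)cc2c1O[C@H](C(C)(C)O)CO2
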